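The target is read as a fully aromatic 2,3-disubstituted naphthalene to which a guaiacyl–H unit has been added across C1=C2: in ring B (the dihydro ring fused to benzo ring A) the sp3 atoms C1 and C2 sit beside a C3=C4 styrene bond. The key step therefore joins a protected guaiacyl lithium to C1 of a flat naphthalene-2-carbaldimine by a chiral-diether-controlled dearomatizing conjugate addition; protonation, hydrolysis and reduction in the same flask fix the trans C1/C2 pair. The naphthalene is built regiospecifically by a Heck/aldol annulation of a bromobenzaldehyde with 4-methyl itaconate, and a late oxidation of the C3 arm gives the enal.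

Key step: step 7

Numbering: every intermediate is numbered as the target dihydronaphthalene (C1 aryl-bearing, C2, C3, C4, C4a, C5 to C8, C8a; C6 carries OMe, C7 the phenol oxygen), unless a systematic name is given.

Assumption: the (R,R)-enantiomer of 1,2-dimethoxy-1,2-diphenylethane is taken as the one that directs the aryl group to the face of C1 giving 1S; should a trial show the opposite sense, the (S,S)-ligand would be used with no other change.

Step 1
Reactants: 1 2-bromo-5-hydroxy-4-methoxybenzaldehyde
Product: 2 2-bromo-4-methoxy-5-(triisopropylsilyloxy)benzaldehyde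
Conditions: TIPSCl, imidazole, DMF, rt
Reagents that add atoms: chlorotriisopropylsilane, CC(C)[Si](Cl)(C(C)C)C(C)C
Why: Imidazole-mediated silylation of the phenol gives a hindered aryl silyl ether that should withstand the amine base, hydrides and aryllithium used later and fall only to fluoride.

Step 2
Reactants: 2 2-bromo-4-methoxy-5-(triisopropylsilyloxy)benzaldehyde; 3 4-methyl hydrogen itaconate
Product: 5 3-(methoxycarbonyl)-7-methoxy-6-(triisopropylsilyloxy)naphthalene-2-carboxylic acid, via Heck adduct 4 (not isolated)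
Conditions: Pd(OAc)2 (5 mol %), P(o-tol)3, Et3N (5 equiv), DMF, molecular sieves (4 Å), 100 °C; aq. citric acid work-up
Reagents that add atoms: none
Why: Mizoroki–Heck arylation at the CH2 terminus of the itaconate is followed in the same flask by intramolecular aldol (Knoevenagel-type) condensation of the CH2CO2Me carbon with the ortho-formyl group and dehydration to the naphthalene, and because the bromide carbon can only become C4a and the formyl carbon C1, the free acid must end at C3 and the ester at C2.

Step 3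
Reactants: 5 3-(methoxycarbonyl)-7-methoxy-6-(triisopropylsilyloxy)naphthalene-2-carboxylic acid
Product: 7 6-methoxy-7-(triisopropylsilyloxy)naphtho[2,3-c]furan-1(3H)-one, via hydroxy ester 6 (not isolated)
Conditions: BH3·SMe2, THF, 0 °C to rt; MeOH; TsOH (cat.), toluene, 50 °C
Reagents that add atoms: none
Why: Chemoselective borane reduction of the carboxylic acid beside the methyl ester, then acid-catalysed lactonization (phthalide formation), stores C3 at the alcohol level and C2 at the acyl level in one ring.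

Step 4
Reactants: 7 6-methoxy-7-(triisopropylsilyloxy)naphtho[2,3-c]furan-1(3H)-one
Product: 8 6-methoxy-7-(triisopropylsilyloxy)-1,3-dihydronaphtho[2,3-c]furan-1-ol (racemic at the hemiacetal carbon)
Conditions: diisobutylaluminium hydride (1.15 equiv), CH2Cl2, −78 °C; aq. potassium sodium tartrate
Reagents that add atoms: none
Why: Partial reduction of an aryl-fused γ-lactone to the lactol, the tetrahedral aluminium alkoxide holding the aldehyde level at −78 °C until work-up.

Step 5
Reactants: 8 6-methoxy-7-(triisopropylsilyloxy)-1,3-dihydronaphtho[2,3-c]furan-1-ol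
Product: 10 (E)-N-cyclohexyl-1-[6-methoxy-3-(triethylsilyloxymethyl)-7-(triisopropylsilyloxy)naphthalen-2-yl]methanimine, via hydroxy imine 9 (not isolated)
Conditions: cyclohexylamine, MgSO4, CH2Cl2, rt; then Et3N, TESCl, DMAP (cat.), 0 °C; filtration through basic alumina
Reagents that add atoms: cyclohexylamine, NC1CCCCC1; chlorotriethylsilane, CC[Si](Cl)(CC)CC
Why: Imine condensation of the ring-open hydroxy aldehyde form of the lactol with a primary amine, then silylation of the freed primary alcohol, should lock the open (E)-aldimine whose N-cyclohexyl group favours conjugate over direct addition.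

Step 6
Reactants: 11 4-bromo-2-methoxyphenol
Product: 12 (4-bromo-2-methoxyphenoxy)triisopropylsilane
Conditions: TIPSCl, imidazole, DMF, rt
Reagents that add atoms: chlorotriisopropylsilane, CC(C)[Si](Cl)(C(C)C)C(C)C
Why: Imidazole-mediated silylation of the phenol gives a non-coordinating protecting group that survives bromine–lithium exchange and sits para to the carbanion, so no silyl migration is possible.

Step 7
Reactants: 10 (E)-N-cyclohexyl-1-[6-methoxy-3-(triethylsilyloxymethyl)-7-(triisopropylsilyloxy)naphthalen-2-yl]methanimine; 12 (4-bromo-2-methoxyphenoxy)triisopropylsilane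
Product: 17 [(1S,2R)-6-methoxy-1-[3-methoxy-4-(triisopropylsilyloxy)phenyl]-3-(triethylsilyloxymethyl)-7-(triisopropylsilyloxy)-1,2-dihydronaphthalen-2-yl]methanol, via aryllithium 13 (not isolated), via lithium aza-enolate 14 (not isolated), via imine 15 (not isolated), via aldehyde 16 (not isolated)
Conditions: 12, t-BuLi (2 equiv), toluene–Et2O (10:1), −78 °C; (R,R)-1,2-dimethoxy-1,2-diphenylethane (1.4 equiv per Li), then 10, toluene, −45 °C; MeOH, −78 °C; NaOAc–AcOH buffer (pH 4.5), THF–H2O, 0 °C to rt; then NaBH4, MeOH, 0 °C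
Reagents that add atoms: water, O
Why: The diether-complexed aryllithium 13 binds the imine nitrogen of 10 and transfers its aryl group in a 1,4-sense to C1, the only ring carbon conjugated to C=N through the C1=C2 bond of highest double-bond character, which dearomatizes ring B and leaves the lithium aza-enolate 14 with the C3=C4 styrene bond intact. The closest known reaction type is the chiral-diether-mediated asymmetric conjugate addition of aryllithiums to N-cyclohexyl naphthaldimines, the external-ligand relative of the oxazoline-directed dearomatizing additions to naphthalenes. No ring is closed; ring B is kept and only loses its aromaticity. C1 is set by the C2-symmetric diether on lithium, which differentiates the two faces of the flat naphthalene; C2 is set under thermodynamic control after C-protonation, the buffered hydrolysis letting the aldehyde settle trans with aryl and formyl both pseudoaxial (no peri strain with H8, no A(1,2) strain with the C3 arm) before borohydride freezes it. The step needs 1,4- over 1,2-addition and α- over γ-reprotonation: the bulky N-cyclohexyl group and the flanking CH2OSiEt3 arm shield the imine carbon and hold the nitrogen on the C1 side, and reduction directly after equilibration should keep the C3=C4 bond from moving into conjugation.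

Step 8
Reactants: 17 [(1S,2R)-6-methoxy-1-[3-methoxy-4-(triisopropylsilyloxy)phenyl]-3-(triethylsilyloxymethyl)-7-(triisopropylsilyloxy)-1,2-dihydronaphthalen-2-yl]methanol
Product: 18 triethyl({(1S,2R)-6-methoxy-1-[3-methoxy-4-(triisopropylsilyloxy)phenyl]-7-(triisopropylsilyloxy)-2-(triisopropylsilyloxymethyl)-1,2-dihydronaphthalen-3-yl}methoxy)silane
Conditions: TIPSCl, imidazole, DMAP (cat.), DMF, rt
Reagents that add atoms: chlorotriisopropylsilane, CC(C)[Si](Cl)(C(C)C)C(C)C
Why: Silylation of the primary alcohol on C2 masks the hydroxyl that would otherwise close a lactol onto the future C3 aldehyde and be over-oxidized to the lactone.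

Step 9
Reactants: 18 triethyl({(1S,2R)-6-methoxy-1-[3-methoxy-4-(triisopropylsilyloxy)phenyl]-7-(triisopropylsilyloxy)-2-(triisopropylsilyloxymethyl)-1,2-dihydronaphthalen-3-yl}methoxy)silane
Product: 19 (1S,2R)-6-methoxy-1-[3-methoxy-4-(triisopropylsilyloxy)phenyl]-7-(triisopropylsilyloxy)-2-(triisopropylsilyloxymethyl)-1,2-dihydronaphthalene-3-carbaldehyde
Conditions: (COCl)2, DMSO, CH2Cl2, −78 to −30 °C; Et3N, −78 °C to rt
Reagents that add atoms: none
Why: A Swern oxidation run with warming converts a primary triethylsilyl ether directly into the aldehyde (oxidative desilylation through the alkoxysulfonium salt) while triisopropylsilyl ethers stay inert, so the conjugated enal should form without touching C1 or C2.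

Step 10
Reactants: 19 (1S,2R)-6-methoxy-1-[3-methoxy-4-(triisopropylsilyloxy)phenyl]-7-(triisopropylsilyloxy)-2-(triisopropylsilyloxymethyl)-1,2-dihydronaphthalene-3-carbaldehyde
Product: 20 (1S,2R)-7-hydroxy-1-(4-hydroxy-3-methoxyphenyl)-2-(hydroxymethyl)-6-methoxy-1,2-dihydronaphthalene-3-carbaldehyde
Conditions: tetrabutylammonium fluoride, AcOH (1:1), THF, 0 °C to rt, argon
Reagents that add atoms: none
Why: Fluoride-induced desilylation removes the two aryl and the one primary triisopropylsilyl ether, and the acetic acid buffer keeps the phenoxides and the oxidation-prone dihydronaphthalene away from strong base.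

Compound list
1 | 2-bromo-5-hydroxy-4-methoxybenzaldehyde (6-bromoisovanillin) | O=Cc1cc(O)c(OC)cc1Br | starting material
2 | 2-bromo-4-methoxy-5-(triisopropylsilyloxy)benzaldehyde | O=Cc1cc(O[Si](C(C)C)(C(C)C)C(C)C)c(OC)cc1Br | intermediate
3 | 4-methyl hydrogen itaconate (2-methylidenebutanedioic acid 4-methyl ester) | C=C(CC(=O)OC)C(=O)O | starting material
4 | (E)-2-{[2-formyl-5-methoxy-4-(triisopropylsilyloxy)phenyl]methylidene}butanedioic acid 4-methyl ester (Heck adduct, not isolated) | O=Cc1cc(O[Si](C(C)C)(C(C)C)C(C)C)c(OC)cc1/C=C(\CC(=O)OC)C(=O)O | intermediate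
5 | 3-(methoxycarbonyl)-7-methoxy-6-(triisopropylsilyloxy)naphthalene-2-carboxylic acid | COC(=O)c1cc2cc(O[Si](C(C)C)(C(C)C)C(C)C)c(OC)cc2cc1C(=O)O | intermediate
6 | methyl 3-(hydroxymethyl)-6-methoxy-7-(triisopropylsilyloxy)naphthalene-2-carboxylate (hydroxy ester, not isolated) | COC(=O)c1cc2cc(O[Si](C(C)C)(C(C)C)C(C)C)c(OC)cc2cc1CO | intermediate
7 | 6-methoxy-7-(triisopropylsilyloxy)naphtho[2,3-c]furan-1(3H)-one | O=C1OCc2cc3cc(OC)c(O[Si](C(C)C)(C(C)C)C(C)C)cc3cc21 | intermediate
8 | 6-methoxy-7-(triisopropylsilyloxy)-1,3-dihydronaphtho[2,3-c]furan-1-ol (racemic hemiacetal) | OC1OCc2cc3cc(OC)c(O[Si](C(C)C)(C(C)C)C(C)C)cc3cc21 | intermediate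
9 | (E)-N-cyclohexyl-1-[3-(hydroxymethyl)-6-methoxy-7-(triisopropylsilyloxy)naphthalen-2-yl]methanimine (hydroxy imine, not isolated) | OCc1cc2cc(OC)c(O[Si](C(C)C)(C(C)C)C(C)C)cc2cc1/C=N/C3CCCCC3 | intermediate
10 | (E)-N-cyclohexyl-1-[6-methoxy-3-(triethylsilyloxymethyl)-7-(triisopropylsilyloxy)naphthalen-2-yl]methanimine | CC[Si](CC)(CC)OCc1cc2cc(OC)c(O[Si](C(C)C)(C(C)C)C(C)C)cc2cc1/C=N/C3CCCCC3 | intermediate
11 | 4-bromo-2-methoxyphenol | COc1cc(Br)ccc1O | starting material
12 | (4-bromo-2-methoxyphenoxy)triisopropylsilane | COc1cc(Br)ccc1O[Si](C(C)C)(C(C)C)C(C)C | intermediate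
13 | [3-methoxy-4-(triisopropylsilyloxy)phenyl]lithium (not isolated) | COc1cc([Li])ccc1O[Si](C(C)C)(C(C)C)C(C)C | intermediate
14 | lithium cyclohexyl({(1S)-6-methoxy-1-[3-methoxy-4-(triisopropylsilyloxy)phenyl]-3-(triethylsilyloxymethyl)-7-(triisopropylsilyloxy)naphthalen-2(1H)-ylidene}methyl)amide (aza-enolate, not isolated) | COc1cc([C@H]2c3cc(O[Si](C(C)C)(C(C)C)C(C)C)c(OC)cc3C=C(CO[Si](CC)(CC)CC)C2=CN([Li])C4CCCCC4)ccc1O[Si](C(C)C)(C(C)C)C(C)C | intermediate
15 | (E)-N-cyclohexyl-1-{(1S)-6-methoxy-1-[3-methoxy-4-(triisopropylsilyloxy)phenyl]-3-(triethylsilyloxymethyl)-7-(triisopropylsilyloxy)-1,2-dihydronaphthalen-2-yl}methanimine, both C2 epimers (not isolated) | COc1cc([C@H]2c3cc(O[Si](C(C)C)(C(C)C)C(C)C)c(OC)cc3C=C(CO[Si](CC)(CC)CC)C2/C=N/C4CCCCC4)ccc1O[Si](C(C)C)(C(C)C)C(C)C | intermediate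
16 | (1S,2R)-6-methoxy-1-[3-methoxy-4-(triisopropylsilyloxy)phenyl]-3-(triethylsilyloxymethyl)-7-(triisopropylsilyloxy)-1,2-dihydronaphthalene-2-carbaldehyde, trans (not isolated) | COc1cc([C@H]2c3cc(O[Si](C(C)C)(C(C)C)C(C)C)c(OC)cc3C=C(CO[Si](CC)(CC)CC)[C@@H]2C=O)ccc1O[Si](C(C)C)(C(C)C)C(C)C | intermediate
17 | [(1S,2R)-6-methoxy-1-[3-methoxy-4-(triisopropylsilyloxy)phenyl]-3-(triethylsilyloxymethyl)-7-(triisopropylsilyloxy)-1,2-dihydronaphthalen-2-yl]methanol | COc1cc([C@H]2c3cc(O[Si](C(C)C)(C(C)C)C(C)C)c(OC)cc3C=C(CO[Si](CC)(CC)CC)[C@@H]2CO)ccc1O[Si](C(C)C)(C(C)C)C(C)C | intermediate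
18 | triethyl({(1S,2R)-6-methoxy-1-[3-methoxy-4-(triisopropylsilyloxy)phenyl]-7-(triisopropylsilyloxy)-2-(triisopropylsilyloxymethyl)-1,2-dihydronaphthalen-3-yl}methoxy)silane | COc1cc([C@H]2c3cc(O[Si](C(C)C)(C(C)C)C(C)C)c(OC)cc3C=C(CO[Si](CC)(CC)CC)[C@@H]2CO[Si](C(C)C)(C(C)C)C(C)C)ccc1O[Si](C(C)C)(C(C)C)C(C)C | intermediate
19 | (1S,2R)-6-methoxy-1-[3-methoxy-4-(triisopropylsilyloxy)phenyl]-7-(triisopropylsilyloxy)-2-(triisopropylsilyloxymethyl)-1,2-dihydronaphthalene-3-carbaldehyde | COc1cc([C@H]2c3cc(O[Si](C(C)C)(C(C)C)C(C)C)c(OC)cc3C=C(C=O)[C@@H]2CO[Si](C(C)C)(C(C)C)C(C)C)ccc1O[Si](C(C)C)(C(C)C)C(C)C | intermediate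
20 | (1S,2R)-7-hydroxy-1-(4-hydroxy-3-methoxyphenyl)-2-(hydroxymethyl)-6-methoxy-1,2-dihydronaphthalene-3-carbaldehyde | COc1cc([C@H]2c3cc(O)c(OC)cc3C=C(C=O)[C@@H]2CO)ccc1O | target

Total step count: 10. Longest linear sequence: 9 steps (steps 1 to 5, then 7 to 10); step 6 is the one-step side branch.

Steps most likely to fail

Step 7. The aryllithium may attack the imine carbon or silicon instead of C1. Lithium bromide and the flanking silyloxymethyl arm may erode the facial discrimination of the diether complex. The C3=C4 bond may drift into conjugation with the formyl group while C2 equilibrates. The fallback replaces the external ligand by a covalent auxiliary; it sets out from lactol 8 and comes back at aldehyde 16. Lactol 8 is condensed with the appropriate enantiomer of 1-methoxy-3,3-dimethylbutan-2-amine (the methyl ether of tert-leucinol) to give the hydroxy imine F1, which is silylated as in step 5 to the triethylsilyl-protected chiral imine F2. Aryllithium 13 then adds in THF at −78 °C under chelation control (lithium held between N and OMe, aryl delivered away from tert-butyl) to give the lithium aza-enolate F3. C-protonation gives the imine F4, and buffered hydrolysis releases the auxiliary and the trans aldehyde 16, which is reduced as before to 17. The amine enantiomer is chosen to deliver 1S.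

Step 2. Oxidative addition may be slow and the catalyst may be deactivated by the free carboxylate. The double bond may isomerize without ring closure, or the aryl silyl ether may be lost at 100 °C. The fallback makes the C4–C4a bond by formylation instead of a Heck reaction; it sets out from 2 and comes back at the Heck adduct 4. Aldehyde 2 is protected (ethylene glycol, TsOH, toluene) as 2-[2-bromo-4-methoxy-5-(triisopropylsilyloxy)phenyl]-1,3-dioxolane F5. Bromine–lithium exchange (n-BuLi, THF, −78 °C) and DMF give 2-(1,3-dioxolan-2-yl)-5-methoxy-4-(triisopropylsilyloxy)benzaldehyde F6. Horner–Wadsworth–Emmons olefination with 1-tert-butyl 4-methyl 2-(diethoxyphosphoryl)butanedioate F7 (from tert-butyl diethylphosphonoacetate and methyl bromoacetate, NaH, THF) gives the (E)-arylidene succinate F8. TFA in wet CH2Cl2 removes the acetal and the tert-butyl ester to give 4, which is cyclized with Et3N in DMF at 100 °C to 5.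

Step 9. Exchange of the triethylsilyl ether with the chlorosulfonium salt may be sluggish, with chlorination or methylthiomethylation of the electron-rich rings competing on warming. The fallback separates deprotection from oxidation; it sets out from 18 and comes back at 19. Pyridinium p-toluenesulfonate in MeOH at 0 °C cleaves only the primary triethylsilyl ether to give the allylic alcohol {(1S,2R)-6-methoxy-1-[3-methoxy-4-(triisopropylsilyloxy)phenyl]-7-(triisopropylsilyloxy)-2-(triisopropylsilyloxymethyl)-1,2-dihydronaphthalen-3-yl}methanol F9. MnO2 in CH2Cl2 then oxidizes it to 19; with the C2 hydroxymethyl group silylated no lactol can form.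

Further compounds
F1 | step 7 | (E)-1-[3-(hydroxymethyl)-6-methoxy-7-(triisopropylsilyloxy)naphthalen-2-yl]-N-(1-methoxy-3,3-dimethylbutan-2-yl)methanimine (one enantiomer; the SMILES of F1 to F4 omit the configuration of the auxiliary) | OCc1cc2cc(OC)c(O[Si](C(C)C)(C(C)C)C(C)C)cc2cc1/C=N/C(COC)C(C)(C)C
F2 | step 7 | (E)-1-[6-methoxy-3-(triethylsilyloxymethyl)-7-(triisopropylsilyloxy)naphthalen-2-yl]-N-(1-methoxy-3,3-dimethylbutan-2-yl)methanimine | CC[Si](CC)(CC)OCc1cc2cc(OC)c(O[Si](C(C)C)(C(C)C)C(C)C)cc2cc1/C=N/C(COC)C(C)(C)C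
F3 | step 7 | lithium (1-methoxy-3,3-dimethylbutan-2-yl)({(1S)-6-methoxy-1-[3-methoxy-4-(triisopropylsilyloxy)phenyl]-3-(triethylsilyloxymethyl)-7-(triisopropylsilyloxy)naphthalen-2(1H)-ylidene}methyl)amide | COc1cc([C@H]2c3cc(O[Si](C(C)C)(C(C)C)C(C)C)c(OC)cc3C=C(CO[Si](CC)(CC)CC)C2=CN([Li])C(COC)C(C)(C)C)ccc1O[Si](C(C)C)(C(C)C)C(C)C
F4 | step 7 | (E)-1-{(1S)-6-methoxy-1-[3-methoxy-4-(triisopropylsilyloxy)phenyl]-3-(triethylsilyloxymethyl)-7-(triisopropylsilyloxy)-1,2-dihydronaphthalen-2-yl}-N-(1-methoxy-3,3-dimethylbutan-2-yl)methanimine, both C2 epimers | COc1cc([C@H]2c3cc(O[Si](C(C)C)(C(C)C)C(C)C)c(OC)cc3C=C(CO[Si](CC)(CC)CC)C2/C=N/C(COC)C(C)(C)C)ccc1O[Si](C(C)C)(C(C)C)C(C)C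
F5 | step 2 | 2-[2-bromo-4-methoxy-5-(triisopropylsilyloxy)phenyl]-1,3-dioxolane | Brc1cc(OC)c(O[Si](C(C)C)(C(C)C)C(C)C)cc1C1OCCO1
F6 | step 2 | 2-(1,3-dioxolan-2-yl)-5-methoxy-4-(triisopropylsilyloxy)benzaldehyde | O=Cc1cc(OC)c(O[Si](C(C)C)(C(C)C)C(C)C)cc1C1OCCO1
F7 | step 2 | 1-tert-butyl 4-methyl 2-(diethoxyphosphoryl)butanedioate | CCOP(=O)(OCC)C(CC(=O)OC)C(=O)OC(C)(C)C
F8 | step 2 | 1-tert-butyl 4-methyl (E)-2-{[2-(1,3-dioxolan-2-yl)-5-methoxy-4-(triisopropylsilyloxy)phenyl]methylidene}butanedioate | COC(=O)C/C(C(=O)OC(C)(C)C)=C\c1cc(OC)c(O[Si](C(C)C)(C(C)C)C(C)C)cc1C1OCCO1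
F9 | step 9 | {(1S,2R)-6-methoxy-1-[3-methoxy-4-(triisopropylsilyloxy)phenyl]-7-(triisopropylsilyloxy)-2-(triisopropylsilyloxymethyl)-1,2-dihydronaphthalen-3-yl}methanol | COc1cc([C@H]2c3cc(O[Si](C(C)C)(C(C)C)C(C)C)c(OC)cc3C=C(CO)[C@@H]2CO[Si](C(C)C)(C(C)C)C(C)C)ccc1O[Si](C(C)C)(C(C)C)C(C)C
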